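**Retrosynthetic overview**

1. Numbering (germacranolide): C8 is the lactone O–CH, C9 its CH2, C10 the methyl-bearing quaternary carbon, C1 the furanone C=O, C2 the furanone CH=, C3 the furanone O–C=, C4(C15H2OH)=C5, C6 the angelate carbinol, C7 the ring-fusion CH, C11–C13 the methylene-lactone carbons; O8 is the oxygen on C8.
2. The ten-membered carbocycle is closed last by ring-closing metathesis at C4=C5. Before that, the angelate comes from Mitsunobu inversion at C6, and C6–C7 plus the α-methylene lactone come from Barbier allylation of acrolein with a 3-(bromomethyl)butenolide built on O8.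
3. The 3(2H)-furanone (O–C3=C2–C1(=O)–C10) comes from a bicyclic tetronate by addition of the C4 vinyllithium to C3 and acid-induced carbonyl transposition, which also cuts the temporary O8–C1 bond and frees the C8 hydroxyl.
4. Key disconnection: the five-membered ring O/C3/C2/C1/C10 is grown from a cyclobutanone C3/C2/C1/C10 by Baeyer–Villiger insertion of the ring oxygen into the C3–C10 bond. The cyclobutanone comes from dichloroketene and the enol ether C1=C10 of a 2,3-dihydrofuran whose ring oxygen is O8.
5. Enabling feature: C10 is fully substituted, bonded to the ring oxygen and flanked by C1 at ketone level. It is therefore the migrating carbon (with retention) and can first be set as an all-carbon quaternary centre by a C8-directed [2+2]. Ring order: dihydrofuran (temporary) → cyclobutanone → γ-lactone/tetronate → furanone → butenolide → methylene lactone → carbocycle.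

Key step: step 5

Remark (assumption): the indium allylation of step 12 is taken to pass through the closed six-membered transition state, so its product is drawn as the (6R)-carbinol, which step 13 inverts.

**Route**

Step 1
Reactants: 1 rac-2-vinyloxirane
Product: 2 (R)-2-vinyloxirane
Conditions: (R,R)-(salen)Co(III)OAc (cat.), H2O (0.55 equiv), 0 °C→rt; distil
Reagents that add atoms: none
Why: Hydrolytic kinetic resolution (Jacobsen type): the catalyst enantiomer that hydrolyses the (S)-epoxide is used, so the (R)-epoxide carrying the future C8 configuration should be recovered in high enantiomeric purity.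

Step 2
Reactants: 2 (R)-2-vinyloxirane; 3 propanoic acid
Product: 5 (3RS,5S)-3-methyl-5-vinyldihydrofuran-2(3H)-one, via hydroxy acid 4 (not isolated)
Conditions: 3, LDA (2.2 equiv), THF, −78→0 °C; 2, 0→40 °C; 1 M HCl; PPTS (cat.), CH2Cl2, rt
Reagents that add atoms: none
Why: Epoxide opening by a carboxylic acid dianion at the unhindered terminal carbon leaves the C8 stereocentre untouched and acid closes the γ-lactone; the C10 epimer mixture does not matter because C10 becomes sp2 in step 4.

Step 3
Reactants: 5 (3RS,5S)-3-methyl-5-vinyldihydrofuran-2(3H)-one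
Product: 6 (3RS,5S)-3-methyl-5-vinyltetrahydrofuran-2-ol
Conditions: DIBAL-H (1.1 equiv), CH2Cl2, −78 °C; Rochelle salt
Reagents that add atoms: none
Why: DIBAL-H adds one hydride to the lactone carbonyl and the aluminate survives at −78 °C, the standard lactone-to-lactol reduction; the anomer mixture is of no consequence.

Step 4
Reactants: 6 (3RS,5S)-3-methyl-5-vinyltetrahydrofuran-2-ol
Product: 8 (S)-4-methyl-2-vinyl-2,3-dihydrofuran, via anomeric mesylate 7 (not isolated)
Conditions: MsCl, Et3N, CH2Cl2, −20 °C→reflux; used as a solution (volatile)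
Reagents that add atoms: none
Why: Anomeric mesylation and base-induced loss of methanesulfonic acid toward the only β-hydrogen (on the methyl-bearing carbon) is the usual lactol-to-2,3-dihydrofuran dehydration and gives the enol ether C1=C10.

Step 5
Reactants: 8 (S)-4-methyl-2-vinyl-2,3-dihydrofuran
Product: 10 (3aS,5S,6aR)-3,3-dichloro-6a-methyl-5-vinyltetrahydrofuro[3,2-b]furan-2(3H)-one, via dichlorocyclobutanone 9 (not isolated)
Conditions: Cl3CCOCl, Zn–Cu, Et2O/DME, 0 °C→rt; filter; then mCPBA, CH2Cl2, 0 °C→rt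
Reagents that add atoms: trichloroacetyl chloride ClC(=O)C(Cl)(Cl)Cl; mCPBA (3-chloroperoxybenzoic acid) OOC(=O)c1cccc(Cl)c1
Why: Dichloroketene, released from trichloroacetyl chloride by zinc, adds to the enol ether C1=C10 in a concerted asynchronous [2+2] in which the nucleophilic methyl-bearing C10 bonds to the ketene carbonyl carbon (future C3) and C1 to CCl2 (future C2); the peracid then adds to the strained ketone and, in the Criegee intermediate, the fully substituted C10 migrates from C3 to oxygen with retention. The closest known reaction type is the dichloroketene–enol ether cycloaddition followed by regioselective Baeyer–Villiger ring expansion to a γ-butyrolactone. The four-membered ring is closed by the [2+2] cycloaddition (cis-fused, suprafacial on the ring olefin), and the five-membered ring O–C3–C2–C1–C10 is not closed but grown from it by the 1,2-shift that inserts one oxygen atom. C10 and C1 are set in the cycloaddition by the C8 vinyl group, which should send the ketene to the opposite face of the dihydrofuran, and C10 keeps its configuration in the migration, so the C10–O bond ends up trans to the C8 substituent as the target requires. The step needs regioselective migration, secured by quaternary C10 against the electron-poor CCl2 carbon, and chemoselectivity for the ketone over the terminal alkene, secured by the high Baeyer–Villiger reactivity of strained α,α-dichlorocyclobutanones.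

Step 6
Reactants: 10 (3aS,5S,6aR)-3,3-dichloro-6a-methyl-5-vinyltetrahydrofuro[3,2-b]furan-2(3H)-one
Product: 11 (5S,6aR)-3-chloro-6a-methyl-5-vinyl-6,6a-dihydrofuro[3,2-b]furan-2(5H)-one
Conditions: DBU, toluene, rt→60 °C
Reagents that add atoms: none
Why: E2 dehydrochlorination: the only β-hydrogen is on the ring-fusion carbon C1, so loss of HCl can only give the chlorinated vinylogous carbonate (chlorotetronate), which moves the ketone oxidation level onto C1 and touches neither C8 nor C10.

Step 7
Reactants: 11 (5S,6aR)-3-chloro-6a-methyl-5-vinyl-6,6a-dihydrofuro[3,2-b]furan-2(5H)-one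
Product: 12 (5S,6aR)-6a-methyl-5-vinyl-6,6a-dihydrofuro[3,2-b]furan-2(5H)-one
Conditions: Zn dust, AcOH, 40 °C
Reagents that add atoms: none
Why: Reductive dehalogenation of an α-halo-α,β-unsaturated lactone by zinc in acetic acid (electron transfer to the conjugated ester, loss of chloride, protonation) is a known reaction type and should leave the isolated vinyl group and C10 untouched.

Step 8
Reactants: 13 2-bromoprop-2-en-1-ol
Product: 14 [(2-bromoprop-2-en-1-yl)oxy](tert-butyl)diphenylsilane
Conditions: TBDPSCl, imidazole, CH2Cl2, rt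
Reagents that add atoms: tert-butyl(chloro)diphenylsilane CC(C)(C)[Si](Cl)(c1ccccc1)c1ccccc1
Why: Standard silylation of a primary alcohol; the bulky TBDPS group is chosen to survive the acid of step 9 and to resist O→C silyl migration in the lithium reagent.

Step 9
Reactants: 12 (5S,6aR)-6a-methyl-5-vinyl-6,6a-dihydrofuro[3,2-b]furan-2(5H)-one; 14 [(2-bromoprop-2-en-1-yl)oxy](tert-butyl)diphenylsilane
Product: 17 (R)-5-{3-[(tert-butyldiphenylsilyl)oxy]prop-1-en-2-yl}-2-[(S)-2-hydroxybut-3-en-1-yl]-2-methylfuran-3(2H)-one, via vinyllithium 15 (not isolated), via lithium hemiketal 16 (not isolated)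
Conditions: 14, t-BuLi (2 equiv), Et2O, −78 °C; 12, −78 °C; then 1 M HCl, THF, 0 °C
Reagents that add atoms: none
Why: Bromine–lithium exchange gives the 2-lithioallyl ether, which adds 1,2 to the lactone carbonyl C3 of the vinylogous carbonate (Stork–Danheiser-type alkylative carbonyl transposition); acid ionises the hemiketal to a 2H-furanium ion, water adds at C1 and the tethered alkoxide O8 leaves, so the 3(2H)-furanone and the free C8 hydroxyl should be unmasked together with C10 untouched.

Step 10
Reactants: 17 (R)-5-{3-[(tert-butyldiphenylsilyl)oxy]prop-1-en-2-yl}-2-[(S)-2-hydroxybut-3-en-1-yl]-2-methylfuran-3(2H)-one; 18 2-(bromomethyl)acrylic acid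
Product: 19 (S)-1-[(R)-5-{3-[(tert-butyldiphenylsilyl)oxy]prop-1-en-2-yl}-2-methyl-3-oxo-2,3-dihydrofuran-2-yl]but-3-en-2-yl 2-(bromomethyl)acrylate
Conditions: DCC, DMAP (cat.), CH2Cl2, 0 °C
Reagents that add atoms: none
Why: Steglich esterification of the secondary allylic alcohol, kept cold and with little DMAP so that the allylic bromide of the acid is not attacked; no stereocentre is involved.

Step 11
Reactants: 19 (S)-1-[(R)-5-{3-[(tert-butyldiphenylsilyl)oxy]prop-1-en-2-yl}-2-methyl-3-oxo-2,3-dihydrofuran-2-yl]but-3-en-2-yl 2-(bromomethyl)acrylate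
Product: 20 (R)-2-{[(S)-4-(bromomethyl)-5-oxo-2,5-dihydrofuran-2-yl]methyl}-5-{3-[(tert-butyldiphenylsilyl)oxy]prop-1-en-2-yl}-2-methylfuran-3(2H)-one
Conditions: Grubbs II (cat.), CH2Cl2, 40 °C
Reagents that add atoms: none
Why: Ring-closing metathesis between the terminal vinyl group on C8 and the acrylate olefin closes the five-membered butenolide, which should be far faster than any reaction of the hindered, conjugated 1,1-disubstituted C4 olefin; allylic bromides are tolerated by ruthenium carbenes.

Step 12
Reactants: 20 (R)-2-{[(S)-4-(bromomethyl)-5-oxo-2,5-dihydrofuran-2-yl]methyl}-5-{3-[(tert-butyldiphenylsilyl)oxy]prop-1-en-2-yl}-2-methylfuran-3(2H)-one; 21 acrolein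
Product: 23 (R)-5-{3-[(tert-butyldiphenylsilyl)oxy]prop-1-en-2-yl}-2-({(2S,3S)-3-[(R)-1-hydroxyprop-2-en-1-yl]-4-methylidene-5-oxooxolan-2-yl}methyl)-2-methylfuran-3(2H)-one, via allylindium 22 (not isolated)
Conditions: In powder, 21 (excess), THF/H2O, rt
Reagents that add atoms: none
Why: Indium-mediated Barbier allylation with γ-attack (SE2′) of the butenolide-derived allylmetal: bond formation at C7 anti to the C8 side chain should give the trans-lactone with its exocyclic methylene, the ring-locked (E)-type allylmetal in a Zimmerman–Traxler chair should give the 6,7-anti (6R) carbinol, and allylindium reagents select the aldehyde over the hindered vinylogous-ester carbonyl C1.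

Step 13
Reactants: 23 (R)-5-{3-[(tert-butyldiphenylsilyl)oxy]prop-1-en-2-yl}-2-({(2S,3S)-3-[(R)-1-hydroxyprop-2-en-1-yl]-4-methylidene-5-oxooxolan-2-yl}methyl)-2-methylfuran-3(2H)-one; 24 angelic acid
Product: 25 (S)-1-[(2S,3R)-2-{[(R)-5-{3-[(tert-butyldiphenylsilyl)oxy]prop-1-en-2-yl}-2-methyl-3-oxo-2,3-dihydrofuran-2-yl]methyl}-4-methylidene-5-oxooxolan-3-yl]prop-2-en-1-yl (Z)-2-methylbut-2-enoate
Conditions: PPh3, DIAD, toluene, 0 °C→rt
Reagents that add atoms: none
Why: Mitsunobu esterification: SN2 displacement of the activated C6 alcohol by angelate inverts C6 to the required (S) configuration, and because the acid is never activated at its carbonyl the Z geometry of the angelate should be kept.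

Step 14
Reactants: 25 (S)-1-[(2S,3R)-2-{[(R)-5-{3-[(tert-butyldiphenylsilyl)oxy]prop-1-en-2-yl}-2-methyl-3-oxo-2,3-dihydrofuran-2-yl]methyl}-4-methylidene-5-oxooxolan-3-yl]prop-2-en-1-yl (Z)-2-methylbut-2-enoate
Product: 26 15-O-TBDPS ether of the target (bridged ten-membered carbocycle with 4Z olefin)
Conditions: Hoveyda–Grubbs II (cat.), toluene, high dilution, 80–100 °C
Reagents that add atoms: none
Why: Ring-closing metathesis joins the terminal C5 vinyl group and the 1,1-disubstituted C4 olefin with loss of ethylene; the ten-membered ring can only hold the cis (Z) ring olefin, and the electron-poor methylene-lactone and angelate double bonds should stay out of the catalytic cycle.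

Step 15
Reactants: 26 15-O-TBDPS ether of the target
Product: 27 CNP0176514.1 (target)
Conditions: HF·pyridine, THF/pyridine, 0 °C→rt
Reagents that add atoms: none
Why: Fluoride cleaves the primary silyl ether under mildly acidic, non-nucleophilic conditions that should spare the angelate, the α-methylene lactone and the furanone.

**Compound list**

1 | rac-2-vinyloxirane (butadiene monoxide) | C=CC1CO1 | starting material
2 | (R)-2-vinyloxirane | C=C[C@@H]1CO1 | intermediate
3 | propanoic acid | CCC(=O)O | starting material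
4 | (2RS,4S)-4-hydroxy-2-methylhex-5-enoic acid (as its dilithium salt in the flask) | C=C[C@@H](O)CC(C)C(=O)O | intermediate
5 | (3RS,5S)-3-methyl-5-vinyldihydrofuran-2(3H)-one | C=C[C@@H]1CC(C)C(=O)O1 | intermediate
6 | (3RS,5S)-3-methyl-5-vinyltetrahydrofuran-2-ol (anomer mixture) | C=C[C@@H]1CC(C)C(O)O1 | intermediate
7 | (3RS,5S)-3-methyl-5-vinyltetrahydrofuran-2-yl methanesulfonate | C=C[C@@H]1CC(C)C(OS(C)(=O)=O)O1 | intermediate
8 | (S)-4-methyl-2-vinyl-2,3-dihydrofuran | C=C[C@@H]1CC(C)=CO1 | intermediate
9 | (1S,3S,5R)-7,7-dichloro-5-methyl-3-vinyl-2-oxabicyclo[3.2.0]heptan-6-one | C=C[C@@H]1C[C@@]2(C)C(=O)C(Cl)(Cl)[C@H]2O1 | intermediate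
10 | (3aS,5S,6aR)-3,3-dichloro-6a-methyl-5-vinyltetrahydrofuro[3,2-b]furan-2(3H)-one | C=C[C@@H]1C[C@@]2(C)OC(=O)C(Cl)(Cl)[C@H]2O1 | intermediate
11 | (5S,6aR)-3-chloro-6a-methyl-5-vinyl-6,6a-dihydrofuro[3,2-b]furan-2(5H)-one | C=C[C@@H]1C[C@@]2(C)OC(=O)C(Cl)=C2O1 | intermediate
12 | (5S,6aR)-6a-methyl-5-vinyl-6,6a-dihydrofuro[3,2-b]furan-2(5H)-one (bicyclic tetronate) | C=C[C@@H]1C[C@@]2(C)OC(=O)C=C2O1 | intermediate
13 | 2-bromoprop-2-en-1-ol | C=C(Br)CO | starting material
14 | [(2-bromoprop-2-en-1-yl)oxy](tert-butyl)diphenylsilane | C=C(Br)CO[Si](c1ccccc1)(c1ccccc1)C(C)(C)C | intermediate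
15 | {3-[(tert-butyldiphenylsilyl)oxy]prop-1-en-2-yl}lithium | [Li]C(=C)CO[Si](c1ccccc1)(c1ccccc1)C(C)(C)C | intermediate
16 | lithium hemiketal alkoxide from 1,2-addition of 15 to C3 of 12 (epimers at C3) | C=C[C@@H]1C[C@@]2(C)OC(O[Li])(C=C2O1)C(=C)CO[Si](c3ccccc3)(c3ccccc3)C(C)(C)C | intermediate
17 | (R)-5-{3-[(tert-butyldiphenylsilyl)oxy]prop-1-en-2-yl}-2-[(S)-2-hydroxybut-3-en-1-yl]-2-methylfuran-3(2H)-one | C=C[C@@H](O)C[C@@]1(C)OC(=CC1=O)C(=C)CO[Si](c2ccccc2)(c2ccccc2)C(C)(C)C | intermediate
18 | 2-(bromomethyl)acrylic acid | C=C(CBr)C(=O)O | starting material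
19 | (S)-1-[(R)-5-{3-[(tert-butyldiphenylsilyl)oxy]prop-1-en-2-yl}-2-methyl-3-oxo-2,3-dihydrofuran-2-yl]but-3-en-2-yl 2-(bromomethyl)acrylate | C=C[C@@H](OC(=O)C(=C)CBr)C[C@@]1(C)OC(=CC1=O)C(=C)CO[Si](c2ccccc2)(c2ccccc2)C(C)(C)C | intermediate
20 | (R)-2-{[(S)-4-(bromomethyl)-5-oxo-2,5-dihydrofuran-2-yl]methyl}-5-{3-[(tert-butyldiphenylsilyl)oxy]prop-1-en-2-yl}-2-methylfuran-3(2H)-one | BrCC1=C[C@H](C[C@@]2(C)OC(=CC2=O)C(=C)CO[Si](c3ccccc3)(c3ccccc3)C(C)(C)C)OC1=O | intermediate
21 | acrolein (prop-2-enal) | C=CC=O | starting material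
22 | allylindium dibromide formed from 20 by insertion of indium into the C–Br bond | Br[In](Br)CC1=C[C@H](C[C@@]2(C)OC(=CC2=O)C(=C)CO[Si](c3ccccc3)(c3ccccc3)C(C)(C)C)OC1=O | intermediate
23 | (R)-5-{3-[(tert-butyldiphenylsilyl)oxy]prop-1-en-2-yl}-2-({(2S,3S)-3-[(R)-1-hydroxyprop-2-en-1-yl]-4-methylidene-5-oxooxolan-2-yl}methyl)-2-methylfuran-3(2H)-one (trans-lactone, 6R carbinol) | C=C1C(=O)O[C@@H](C[C@@]2(C)OC(=CC2=O)C(=C)CO[Si](c3ccccc3)(c3ccccc3)C(C)(C)C)[C@@H]1[C@H](O)C=C | intermediate
24 | angelic acid, (Z)-2-methylbut-2-enoic acid | C/C=C(/C)C(=O)O | starting material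
25 | (S)-1-[(2S,3R)-2-{[(R)-5-{3-[(tert-butyldiphenylsilyl)oxy]prop-1-en-2-yl}-2-methyl-3-oxo-2,3-dihydrofuran-2-yl]methyl}-4-methylidene-5-oxooxolan-3-yl]prop-2-en-1-yl (Z)-2-methylbut-2-enoate | C=C1C(=O)O[C@@H](C[C@@]2(C)OC(=CC2=O)C(=C)CO[Si](c3ccccc3)(c3ccccc3)C(C)(C)C)[C@@H]1[C@@H](OC(=O)/C(C)=C\C)C=C | intermediate
26 | 15-O-TBDPS ether of the target (6S,7R,8S,10R; 4Z) | C=C1C(=O)O[C@H]2C[C@@]3(C)OC(=CC3=O)/C(CO[Si](c4ccccc4)(c4ccccc4)C(C)(C)C)=C\[C@H](OC(=O)/C(C)=C\C)[C@H]12 | intermediate
27 | CNP0176514.1 (6S,7R,8S,10R; 4Z; 6-O-angelate, 15-OH, 8,12-olide) | C=C1C(=O)O[C@H]2C[C@@]3(C)OC(=CC3=O)/C(CO)=C\[C@H](OC(=O)/C(C)=C\C)[C@H]12 | target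

**Count and risks**

Total step count: 15. Longest linear sequence: 14 steps (steps 1–7 and 9–15; step 8 is the one-step side branch).

Step 14 (macrocyclisation by metathesis). What may go wrong: closure of the strained, oxygen-bridged ten-membered ring at a 1,1-disubstituted diene terminus is slow, so intermolecular metathesis to oligomers and decay of the carbene can outrun it. Fallback: the C4=C5 bond is installed beforehand with fixed Z geometry and the ring is closed at C6–C7 by an intramolecular Barbier allylation instead; it sets out from tetronate 12. Commercial but-2-yne-1,4-diol is monosilylated (TBDPSCl, NaH, THF) to 4-[(tert-butyldiphenylsilyl)oxy]but-2-yn-1-ol F1. Trans-hydroalumination and iodination (Red-Al, then I2) should convert it into (Z)-4-[(tert-butyldiphenylsilyl)oxy]-3-iodobut-2-en-1-ol F2, which is protected (4-methoxybenzyl trichloroacetimidate, cat. CSA) as the PMB ether F3. Iodine–lithium exchange of F3 (t-BuLi, −78 °C) and addition to 12 with the acid work-up of step 9 should give the (Z)-configured furanone alcohol F4. Esterification with 18 as in step 10 gives the 2-(bromomethyl)acrylate F5, and metathesis as in step 11 the bromomethylbutenolide F6. DDQ then frees the allylic alcohol F7, MnO2 oxidises it to the (Z)-enal F8, and indium-mediated allylation under high dilution should close the ten-membered ring to the macrocyclic carbinol F9 (drawn as the 6R epimer expected from the same closed transition state). Mitsunobu esterification of F9 with 24 under the conditions of step 13 comes back to the route at compound 26.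

Step 13 (inverting esterification). What may go wrong: angelic acid is a weak and hindered pronucleophile and the C6 carbinol is allylic and flanked by the lactone ring, so slow displacement can give way to SN2′ transposition, elimination, partial retention or Z→E isomerisation of the ester. Fallback: inversion and acylation are separated; it sets out from alcohol 23. Mitsunobu reaction with formic acid (PPh3, DIAD) should give the inverted formate F10, and mild methanolysis (KHCO3, MeOH/H2O, 0 °C) the (6S)-alcohol F11. Acyl transfer with retention from the mixed anhydride of 24 and 2,4,6-trichlorobenzoyl chloride (Et3N; then F11, toluene, 80 °C) gives angelate 25, where the route is rejoined.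

Step 9 (organolithium addition to the tetronate). What may go wrong: the vinyllithium can act as a base on the vinylic C2–H of the vinylogous carbonate or add a second time after ring opening, and warming lets the silyl group of 15 migrate from oxygen to carbon. Fallback: the acyl carbon C3 is first converted into a Weinreb amide that takes up exactly one organometallic; it sets out from tetronate 12. Aminolysis with N,O-dimethylhydroxylamine hydrochloride and i-PrMgCl (THF, −20 °C) should open the lactone to the (E)-2-[(3R,5S)-3-hydroxy-3-methyl-5-vinyldihydrofuran-2(3H)-ylidene]-N-methoxy-N-methylacetamide F12. Addition of an excess of 15 (the free tertiary hydroxyl consumes one equivalent) and the same aqueous acid work-up close the furanone through the C10 hydroxyl, release O8 and return to the route at compound 17.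

**Further compounds**

F1 | step 14 | 4-[(tert-butyldiphenylsilyl)oxy]but-2-yn-1-ol | OCC#CCO[Si](c1ccccc1)(c1ccccc1)C(C)(C)C
F2 | step 14 | (Z)-4-[(tert-butyldiphenylsilyl)oxy]-3-iodobut-2-en-1-ol | OC/C=C(\I)CO[Si](c1ccccc1)(c1ccccc1)C(C)(C)C
F3 | step 14 | (Z)-tert-butyl({2-iodo-4-[(4-methoxybenzyl)oxy]but-2-en-1-yl}oxy)diphenylsilane | COc1ccc(COC/C=C(\I)CO[Si](c2ccccc2)(c2ccccc2)C(C)(C)C)cc1
F4 | step 14 | (R)-5-{(Z)-1-[(tert-butyldiphenylsilyl)oxy]-4-[(4-methoxybenzyl)oxy]but-2-en-2-yl}-2-[(S)-2-hydroxybut-3-en-1-yl]-2-methylfuran-3(2H)-one | C=C[C@@H](O)C[C@@]1(C)OC(=CC1=O)/C(CO[Si](c2ccccc2)(c2ccccc2)C(C)(C)C)=C\COCc2ccc(OC)cc2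
F5 | step 14 | 2-(bromomethyl)acrylate of F4 at the C8 hydroxyl | C=C[C@@H](OC(=O)C(=C)CBr)C[C@@]1(C)OC(=CC1=O)/C(CO[Si](c2ccccc2)(c2ccccc2)C(C)(C)C)=C\COCc2ccc(OC)cc2
F6 | step 14 | (R)-2-{[(S)-4-(bromomethyl)-5-oxo-2,5-dihydrofuran-2-yl]methyl}-5-{(Z)-1-[(tert-butyldiphenylsilyl)oxy]-4-[(4-methoxybenzyl)oxy]but-2-en-2-yl}-2-methylfuran-3(2H)-one | BrCC1=C[C@H](C[C@@]2(C)OC(=CC2=O)/C(CO[Si](c3ccccc3)(c3ccccc3)C(C)(C)C)=C\COCc3ccc(OC)cc3)OC1=O
F7 | step 14 | primary allylic alcohol from F6 after removal of the PMB group | BrCC1=C[C@H](C[C@@]2(C)OC(=CC2=O)/C(CO[Si](c3ccccc3)(c3ccccc3)C(C)(C)C)=C\CO)OC1=O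
F8 | step 14 | (Z)-enal from oxidation of F7 | BrCC1=C[C@H](C[C@@]2(C)OC(=CC2=O)/C(CO[Si](c3ccccc3)(c3ccccc3)C(C)(C)C)=C\C=O)OC1=O
F9 | step 14 | macrocyclic (6R)-carbinol, 15-O-TBDPS, trans-fused methylene lactone | C=C1C(=O)O[C@H]2C[C@@]3(C)OC(=CC3=O)/C(CO[Si](c4ccccc4)(c4ccccc4)C(C)(C)C)=C\[C@@H](O)[C@H]12
F10 | step 13 | (6S)-formate obtained from 23 with inversion | C=C1C(=O)O[C@@H](C[C@@]2(C)OC(=CC2=O)C(=C)CO[Si](c3ccccc3)(c3ccccc3)C(C)(C)C)[C@@H]1[C@@H](OC=O)C=C
F11 | step 13 | (6S)-alcohol, C6 epimer of 23 | C=C1C(=O)O[C@@H](C[C@@]2(C)OC(=CC2=O)C(=C)CO[Si](c3ccccc3)(c3ccccc3)C(C)(C)C)[C@@H]1[C@@H](O)C=C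
F12 | step 9 | (E)-2-[(3R,5S)-3-hydroxy-3-methyl-5-vinyldihydrofuran-2(3H)-ylidene]-N-methoxy-N-methylacetamide | C=C[C@@H]1C[C@@](C)(O)/C(O1)=C\C(=O)N(C)OC
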